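**Retrosynthetic overview**
1. 33 ⇒ 32: ring-closing metathesis at C5=C6 closes the 10-membered ring last.
2. 32 ⇒ 28: the γ-lactone (C7, C8) comes from hydroxyl-directed epoxidation of the C9 dienol and opening of the epoxide by the C19 tert-butyl ester.
3. 28 ⇒ aldehyde 18 (fragment A: ring A with C2–C5) + enyne ester 27 (fragment B: C6–C8, C17–C19) by nickel-catalysed reductive alkyne–aldehyde coupling (C8–C9).
4. 18 ⇒ enantioselective Diels–Alder of 2 + 3, then the C2 side chain (Grignard, CBS), Saegusa enone, C11/C12 adjustment; 27 ⇒ (S)-Roche ester.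
5. Ring order: cyclohexene (Diels–Alder), γ-lactone (epoxide opening), 10-membered ring (metathesis).

Assumption: positions are numbered as in briaranes (ring A = C1, C10–C14; lactone = C7, C8, C17, C19), and the (R)-catalyst of step 2 is taken to follow the usual formyl C–H···O model and give (1S,6S)-4; if the sense proved opposite, its antipode would be used.

**Fragment A**

Step 1
Reactants: 1 pent-1-en-3-one
Product: 2 (Z)-triisopropyl(penta-1,3-dien-3-yloxy)silane
Conditions: iPr3SiOTf, Et3N, CH2Cl2, 0 °C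
Reagents that add atoms: triisopropylsilyl trifluoromethanesulfonate CC(C)[Si](OS(=O)(=O)C(F)(F)F)(C(C)C)C(C)C
Why: Soft enolisation and O-silylation of the ethyl ketone (silyl enol ether formation) gives the (Z)-2-silyloxy diene whose terminal methyl becomes C20.

Step 2
Reactants: 2 (Z)-triisopropyl(penta-1,3-dien-3-yloxy)silane; 3 ethyl (E)-3-methyl-4-oxobut-2-enoate
Product: 4 ethyl (1S,2S,6S)-6-formyl-2,6-dimethyl-3-[(triisopropylsilyl)oxy]cyclohex-3-ene-1-carboxylate (major endo adduct; the (2R) epimer is carried along)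
Conditions: (R)-o-tolyl-CBS-oxazaborolidine (20 mol%), Tf2NH (18 mol%), CH2Cl2, −78 to −40 °C
Reagents that add atoms: none
Why: Catalytic enantioselective Diels–Alder reaction in which the silyloxy group directs the regiochemistry (C11 to C10, C14 to C1), the (E)-dienophile fixes the C1 methyl cis to the C10 ester, and the aldehyde-bound catalyst sets (1S,10S); the C11 epimers are not separated because C11 is reset in step 10.

Step 3
Reactants: 5 3-methylbut-3-en-1-ol
Product: 6 4-bromo-2-methylbut-1-ene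
Conditions: PBr3, pyridine (cat.), Et2O, 0 °C
Reagents that add atoms: phosphorus tribromide BrP(Br)Br
Why: SN2 displacement of the activated primary alcohol by bromide.

Step 4
Reactants: 4 ethyl (1S,2S,6S)-6-formyl-2,6-dimethyl-3-[(triisopropylsilyl)oxy]cyclohex-3-ene-1-carboxylate; 6 4-bromo-2-methylbut-1-ene
Product: 8 ethyl (1S,2S,6S)-6-(1-hydroxy-4-methylpent-4-en-1-yl)-2,6-dimethyl-3-[(triisopropylsilyl)oxy]cyclohex-3-ene-1-carboxylate (both carbinol epimers), via (3-methylbut-3-en-1-yl)magnesium bromide 7 (not isolated)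
Conditions: Mg, THF, rt; then 4, THF, −78 °C; then H2O
Reagents that add atoms: none
Why: Grignard addition is chemoselective for the aldehyde over the ethyl ester at −78 °C; the carbinol mixture is erased in step 5.

Step 5
Reactants: 8 the carbinol mixture
Product: 9 ethyl (1S,2S,6S)-2,6-dimethyl-6-(4-methylpent-4-enoyl)-3-[(triisopropylsilyl)oxy]cyclohex-3-ene-1-carboxylate
Conditions: Dess–Martin periodinane, pyridine, CH2Cl2, 0 °C to rt
Reagents that add atoms: none
Why: Buffered Dess–Martin oxidation gives the C2 ketone without touching the silyl enol ether.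

Step 6
Reactants: 9 the C2 ketone
Product: 10 ethyl (1S,2S,6S)-6-[(1R)-1-hydroxy-4-methylpent-4-en-1-yl]-2,6-dimethyl-3-[(triisopropylsilyl)oxy]cyclohex-3-ene-1-carboxylate
Conditions: (S)-2-methyl-CBS-oxazaborolidine (0.5 equiv), catecholborane, toluene, −78 °C; then H2O
Reagents that add atoms: none
Why: Corey–Bakshi–Shibata reduction under reagent control, with the quaternary C1 as the large group and the CH2 chain as the small one, gives the (2R) alcohol.

Step 7
Reactants: 10 the (2R) hydroxy ester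
Product: 11 (1R)-1-[(1S,5S,6S)-6-(hydroxymethyl)-1,5-dimethyl-4-[(triisopropylsilyl)oxy]cyclohex-3-en-1-yl]-4-methylpent-4-en-1-ol
Conditions: LiAlH4, Et2O, 0 °C; then H2O
Reagents that add atoms: none
Why: Hydride reduction of the ester (or of any lactone formed between the C2 hydroxyl and the ester) gives the C9 primary alcohol and leaves the silyl enol ether intact.

Step 8
Reactants: 11 the diol
Product: 12 (1R)-1-[(1S,5S,6S)-1,5-dimethyl-6-{[(triethylsilyl)oxy]methyl}-4-[(triisopropylsilyl)oxy]cyclohex-3-en-1-yl]-4-methyl-1-[(triethylsilyl)oxy]pent-4-ene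
Conditions: Et3SiOTf (2.5 equiv), 2,6-lutidine, CH2Cl2, −78 to 0 °C
Reagents that add atoms: triethylsilyl trifluoromethanesulfonate CC[Si](CC)(CC)OS(=O)(=O)C(F)(F)F
Why: Silylation of both hydroxyls gives a primary and a hindered secondary triethylsilyl ether that can be told apart later.

Step 9
Reactants: 12 the bis(triethylsilyl) ether
Product: 13 (4S,5S,6S)-4,6-dimethyl-4-[(1R)-4-methyl-1-[(triethylsilyl)oxy]pent-4-en-1-yl]-5-{[(triethylsilyl)oxy]methyl}cyclohex-2-en-1-one (major; the (6R) epimer is carried along)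
Conditions: Pd(OAc)2 (1.1 equiv), MeCN, 40 °C
Reagents that add atoms: none
Why: Saegusa–Ito oxidation; the silyl enol ether transfers to divalent palladium and β-hydride elimination can only occur toward C14, giving the C13=C14 enone.

Step 10
Reactants: 13 the enone (both C11 epimers)
Product: 15 (4S,5S,6R)-4,6-dimethyl-4-[(1R)-4-methyl-1-[(triethylsilyl)oxy]pent-4-en-1-yl]-5-{[(triethylsilyl)oxy]methyl}cyclohex-2-en-1-one, via lithium dienolate 14 (not isolated)
Conditions: LiN(iPr)2, THF, −78 to −40 °C; then 2,6-di-tert-butyl-4-methylphenol, −78 °C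
Reagents that add atoms: none
Why: Enolisation (only C11 is enolisable) followed by kinetic protonation from the face opposite the C10 CH2OSiEt3 group and the C1 methyl places the C11 methyl cis to the C10 substituent (11R).

Step 11
Reactants: 15 the (6R) enone
Product: 16 (1S,4S,5S,6R)-4,6-dimethyl-4-[(1R)-4-methyl-1-[(triethylsilyl)oxy]pent-4-en-1-yl]-5-{[(triethylsilyl)oxy]methyl}cyclohex-2-en-1-ol
Conditions: NaBH4, CeCl3·7H2O, MeOH, −78 °C
Reagents that add atoms: none
Why: Luche 1,2-reduction; hydride enters from the face opposite the pseudoaxial C10 substituent and gives the 12β alcohol (cis to the C11 methyl).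

Step 12
Reactants: 16 the 12β allylic alcohol
Product: 17 (1R,4S,5S,6R)-4,6-dimethyl-4-[(1R)-4-methyl-1-[(triethylsilyl)oxy]pent-4-en-1-yl]-5-{[(triethylsilyl)oxy]methyl}cyclohex-2-en-1-yl butanoate
Conditions: PPh3, diisopropyl azodicarboxylate, toluene, 0 °C to rt
Reagents that add atoms: butanoic acid CCCC(=O)O
Why: Mitsunobu esterification with SN2 inversion installs the butanoate and sets (12R) in one operation.

Step 13
Reactants: 17 the butanoate
Product: 18 (1R,4S,5S,6R)-5-formyl-4,6-dimethyl-4-[(1R)-4-methyl-1-[(triethylsilyl)oxy]pent-4-en-1-yl]cyclohex-2-en-1-yl butanoate (fragment A)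
Conditions: (COCl)2, DMSO, CH2Cl2, −78 to −40 °C; then Et3N, −78 to 0 °C
Reagents that add atoms: none
Why: Swern conditions oxidise a primary triethylsilyl ether directly to the aldehyde, while the hindered secondary silyl ether and the butanoate are untouched.

**Fragment B**

Step 14
Reactants: 19 methyl (S)-3-hydroxy-2-methylpropanoate
Product: 20 methyl (S)-3-[(tert-butyldimethylsilyl)oxy]-2-methylpropanoate
Conditions: tBuMe2SiCl, imidazole, DMF, rt
Reagents that add atoms: tert-butyldimethylsilyl chloride CC(C)(C)[Si](C)(C)Cl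
Why: Silyl protection of the primary alcohol of the Roche ester, whose stereocentre becomes C17.

Step 15
Reactants: 20 the silyl ether ester
Product: 21 (R)-3-[(tert-butyldimethylsilyl)oxy]-2-methylpropan-1-ol
Conditions: iBu2AlH, CH2Cl2, −78 to 0 °C; then H2O
Reagents that add atoms: none
Why: Hydride reduction of the ester to the primary alcohol without touching the stereocentre.

Step 16
Reactants: 21 the alcohol
Product: 22 (S)-3-[(tert-butyldimethylsilyl)oxy]-2-methylpropanal
Conditions: Dess–Martin periodinane, pyridine, CH2Cl2, 0 °C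
Reagents that add atoms: none
Why: Mild, buffered Dess–Martin oxidation gives the configurationally labile aldehyde, which is used at once.

Step 17
Reactants: 22 the aldehyde
Product: 23 (R)-tert-butyldimethyl[(2-methylbut-3-yn-1-yl)oxy]silane
Conditions: dimethyl (1-diazo-2-oxopropyl)phosphonate, K2CO3, MeOH, 0 °C to rt
Reagents that add atoms: dimethyl (1-diazo-2-oxopropyl)phosphonate COP(=O)(OC)C(=[N+]=[N-])C(C)=O
Why: Ohira–Bestmann (Seyferth–Gilbert) homologation converts the aldehyde into the terminal alkyne (C8≡C7).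

Step 18
Reactants: 23 the terminal alkyne
Product: 24 (R)-tert-butyldimethyl[(2-methylhex-5-en-3-yn-1-yl)oxy]silane
Conditions: bromoethene, Pd(PPh3)4 (3 mol%), CuI (6 mol%), Et2NH, THF, rt
Reagents that add atoms: bromoethene BrC=C
Why: Sonogashira coupling attaches the vinyl group (C6 and its methylene).

Step 19
Reactants: 24 the enyne silyl ether
Product: 25 (R)-2-methylhex-5-en-3-yn-1-ol
Conditions: Bu4NF, THF, 0 °C
Reagents that add atoms: none
Why: Fluoride cleavage of the silyl ether.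

Step 20
Reactants: 25 the enyne alcohol
Product: 26 (R)-2-methylhex-5-en-3-ynoic acid
Conditions: TEMPO (20 mol%), PhI(OAc)2 (2.2 equiv), MeCN/H2O, 0 °C to rt
Reagents that add atoms: water O
Why: Oxoammonium-mediated oxidation takes the primary alcohol through the aldehyde hydrate to the acid under near-neutral conditions that spare the α-stereocentre.

Step 21
Reactants: 26 the acid
Product: 27 tert-butyl (R)-2-methylhex-5-en-3-ynoate (fragment B)
Conditions: tert-butyl 2,2,2-trichloroacetimidate, BF3·OEt2 (cat.), cyclohexane/CH2Cl2, rt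
Reagents that add atoms: tert-butyl 2,2,2-trichloroacetimidate CC(C)(C)OC(=N)C(Cl)(Cl)Cl
Why: Acid-catalysed, base-free tert-butyl esterification avoids racemisation or allene formation at the propargylic α-carbon.

**Coupling and endgame**

Step 22
Reactants: 18 fragment A aldehyde; 27 fragment B enyne ester
Product: 28 tert-butyl (2R,3E)-3-[(R)-[(1S,2S,5R,6R)-5-(butanoyloxy)-2,6-dimethyl-2-[(1R)-4-methyl-1-[(triethylsilyl)oxy]pent-4-en-1-yl]cyclohex-3-en-1-yl](hydroxy)methyl]-2-methylhexa-3,5-dienoate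
Conditions: Ni(cod)2 (20 mol%), P(c-C5H9)3 (40 mol%), Et3B (3 equiv), EtOAc, rt
Reagents that add atoms: none
Why: Nickel-catalysed reductive alkyne–aldehyde coupling (oxidative cyclisation at zerovalent nickel, Et3B as hydride source); the conjugated vinyl group directs C–C bond formation to the distal alkyne carbon C8, cis addition of H and C gives the (E)-alkene, and Felkin–Anh attack anti to the quaternary C1 sets (9R).

Step 23
Reactants: 28 the C9 dienol
Product: 29 tert-butyl (2R)-2-[(2R,3R)-2-[(R)-[(1S,2S,5R,6R)-5-(butanoyloxy)-2,6-dimethyl-2-[(1R)-4-methyl-1-[(triethylsilyl)oxy]pent-4-en-1-yl]cyclohex-3-en-1-yl](hydroxy)methyl]-3-ethenyloxiran-2-yl]propanoate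
Conditions: VO(acac)2 (10 mol%), tBuOOH, CH2Cl2, 0 °C
Reagents that add atoms: tert-butyl hydroperoxide CC(C)(C)OO
Why: Hydroxyl-directed epoxidation touches only the C7=C8 alkene of the allylic alcohol and is erythro-selective because of A(1,2) strain with the C17 substituent, which sets C8.

Step 24
Reactants: 29 the epoxy alcohol
Product: 31 (1R,4S,5S,6R)-5-[(R)-hydroxy[(2S,3R,4R)-3-hydroxy-4-methyl-5-oxo-2-ethenyltetrahydrofuran-3-yl]methyl]-4-[(1R)-1-hydroxy-4-methylpent-4-en-1-yl]-4,6-dimethylcyclohex-2-en-1-yl butanoate, via triethylsilyl ether lactone 30 (not isolated)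
Conditions: CF3CO2H/CH2Cl2/H2O (10:89:1), 0 °C
Reagents that add atoms: none
Why: Acid-promoted lactonisation in which the ester carbonyl opens the vinyl epoxide at allylic C7 with inversion (7S) and loses isobutene, leaving the epoxide oxygen as the tertiary 8-OH; the C2 silyl ether is cleaved in the same pot.

Step 25
Reactants: 31 the triol lactone
Product: 32 (1R,4S,5S,6R)-5-[(R)-acetoxy[(2S,3S,4R)-3-hydroxy-4-methyl-5-oxo-2-ethenyltetrahydrofuran-3-yl]methyl]-4-[(1R)-1-acetoxy-4-methylpent-4-en-1-yl]-4,6-dimethylcyclohex-2-en-1-yl butanoate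
Conditions: Ac2O, DMAP (cat.), pyridine, rt
Reagents that add atoms: acetic anhydride CC(=O)OC(C)=O
Why: DMAP-catalysed acetylation of the two secondary alcohols (C2, C9); the tertiary 8-OH is too hindered to react.

Step 26
Reactants: 32 the diacetate diene
Product: 33 CNP0211702.1 (target; 1S,2R,5Z,7S,8S,9R,10S,11R,12R,17R)
Conditions: second-generation Hoveyda–Grubbs catalyst (20 mol%), toluene (0.001 M), 100 °C
Reagents that add atoms: none
Why: Ring-closing metathesis between the C7 vinyl and the isopropenyl group under high dilution closes the 10-membered ring, whose size constrains the new trisubstituted C5=C6 alkene to Z.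

**Compound list**
1 | pent-1-en-3-one | CCC(=O)C=C | starting material
2 | (Z)-triisopropyl(penta-1,3-dien-3-yloxy)silane | C/C=C(\O[Si](C(C)C)(C(C)C)C(C)C)C=C | intermediate
3 | ethyl (E)-3-methyl-4-oxobut-2-enoate | CCOC(=O)/C=C(C)/C=O | starting material
4 | ethyl (1S,2S,6S)-6-formyl-2,6-dimethyl-3-[(triisopropylsilyl)oxy]cyclohex-3-ene-1-carboxylate (major C11 epimer shown) | CC(C)[Si](C(C)C)(C(C)C)OC1=CC[C@@](C=O)(C)[C@H]([C@@H]1C)C(=O)OCC | intermediate
5 | 3-methylbut-3-en-1-ol | CC(=C)CCO | starting material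
6 | 4-bromo-2-methylbut-1-ene | CC(=C)CCBr | intermediate
7 | (3-methylbut-3-en-1-yl)magnesium bromide (not isolated) | CC(=C)CC[Mg]Br | intermediate
8 | ethyl (1S,2S,6S)-6-(1-hydroxy-4-methylpent-4-en-1-yl)-2,6-dimethyl-3-[(triisopropylsilyl)oxy]cyclohex-3-ene-1-carboxylate (both carbinol epimers) | CC(C)[Si](C(C)C)(C(C)C)OC1=CC[C@@](C(O)CCC(C)=C)(C)[C@H]([C@@H]1C)C(=O)OCC | intermediate
9 | ethyl (1S,2S,6S)-2,6-dimethyl-6-(4-methylpent-4-enoyl)-3-[(triisopropylsilyl)oxy]cyclohex-3-ene-1-carboxylate | CC(C)[Si](C(C)C)(C(C)C)OC1=CC[C@@](C(=O)CCC(C)=C)(C)[C@H]([C@@H]1C)C(=O)OCC | intermediate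
10 | ethyl (1S,2S,6S)-6-[(1R)-1-hydroxy-4-methylpent-4-en-1-yl]-2,6-dimethyl-3-[(triisopropylsilyl)oxy]cyclohex-3-ene-1-carboxylate | CC(C)[Si](C(C)C)(C(C)C)OC1=CC[C@@]([C@H](O)CCC(C)=C)(C)[C@H]([C@@H]1C)C(=O)OCC | intermediate
11 | (1R)-1-[(1S,5S,6S)-6-(hydroxymethyl)-1,5-dimethyl-4-[(triisopropylsilyl)oxy]cyclohex-3-en-1-yl]-4-methylpent-4-en-1-ol | CC(C)[Si](C(C)C)(C(C)C)OC1=CC[C@@]([C@H](O)CCC(C)=C)(C)[C@H]([C@@H]1C)CO | intermediate
12 | bis(triethylsilyl) ether of 11 | CC(C)[Si](C(C)C)(C(C)C)OC1=CC[C@@]([C@H](O[Si](CC)(CC)CC)CCC(C)=C)(C)[C@H]([C@@H]1C)CO[Si](CC)(CC)CC | intermediate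
13 | (4S,5S,6S)-4,6-dimethyl-4-[(1R)-4-methyl-1-[(triethylsilyl)oxy]pent-4-en-1-yl]-5-{[(triethylsilyl)oxy]methyl}cyclohex-2-en-1-one (major C11 epimer shown) | O=C1C=C[C@@]([C@H](O[Si](CC)(CC)CC)CCC(C)=C)(C)[C@H]([C@@H]1C)CO[Si](CC)(CC)CC | intermediate
14 | lithium dienolate of 13 (not isolated) | [Li]OC1=C(C)[C@H](CO[Si](CC)(CC)CC)[C@]([C@H](O[Si](CC)(CC)CC)CCC(C)=C)(C)C=C1 | intermediate
15 | (4S,5S,6R)-4,6-dimethyl-4-[(1R)-4-methyl-1-[(triethylsilyl)oxy]pent-4-en-1-yl]-5-{[(triethylsilyl)oxy]methyl}cyclohex-2-en-1-one | O=C1C=C[C@@]([C@H](O[Si](CC)(CC)CC)CCC(C)=C)(C)[C@H]([C@H]1C)CO[Si](CC)(CC)CC | intermediate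
16 | (1S,4S,5S,6R)-4,6-dimethyl-4-[(1R)-4-methyl-1-[(triethylsilyl)oxy]pent-4-en-1-yl]-5-{[(triethylsilyl)oxy]methyl}cyclohex-2-en-1-ol | O[C@H]1C=C[C@@]([C@H](O[Si](CC)(CC)CC)CCC(C)=C)(C)[C@H]([C@H]1C)CO[Si](CC)(CC)CC | intermediate
17 | (1R,4S,5S,6R)-4,6-dimethyl-4-[(1R)-4-methyl-1-[(triethylsilyl)oxy]pent-4-en-1-yl]-5-{[(triethylsilyl)oxy]methyl}cyclohex-2-en-1-yl butanoate | CCCC(=O)O[C@@H]1C=C[C@@]([C@H](O[Si](CC)(CC)CC)CCC(C)=C)(C)[C@H]([C@H]1C)CO[Si](CC)(CC)CC | intermediate
18 | (1R,4S,5S,6R)-5-formyl-4,6-dimethyl-4-[(1R)-4-methyl-1-[(triethylsilyl)oxy]pent-4-en-1-yl]cyclohex-2-en-1-yl butanoate (fragment A) | CCCC(=O)O[C@@H]1C=C[C@@]([C@H](O[Si](CC)(CC)CC)CCC(C)=C)(C)[C@H]([C@H]1C)C=O | intermediate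
19 | methyl (S)-3-hydroxy-2-methylpropanoate | COC(=O)[C@@H](C)CO | starting material
20 | methyl (S)-3-[(tert-butyldimethylsilyl)oxy]-2-methylpropanoate | COC(=O)[C@@H](C)CO[Si](C)(C)C(C)(C)C | intermediate
21 | (R)-3-[(tert-butyldimethylsilyl)oxy]-2-methylpropan-1-ol | OC[C@@H](C)CO[Si](C)(C)C(C)(C)C | intermediate
22 | (S)-3-[(tert-butyldimethylsilyl)oxy]-2-methylpropanal | O=C[C@@H](C)CO[Si](C)(C)C(C)(C)C | intermediate
23 | (R)-tert-butyldimethyl[(2-methylbut-3-yn-1-yl)oxy]silane | C#C[C@@H](C)CO[Si](C)(C)C(C)(C)C | intermediate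
24 | (R)-tert-butyldimethyl[(2-methylhex-5-en-3-yn-1-yl)oxy]silane | C=CC#C[C@@H](C)CO[Si](C)(C)C(C)(C)C | intermediate
25 | (R)-2-methylhex-5-en-3-yn-1-ol | C=CC#C[C@@H](C)CO | intermediate
26 | (R)-2-methylhex-5-en-3-ynoic acid | C=CC#C[C@@H](C)C(=O)O | intermediate
27 | tert-butyl (R)-2-methylhex-5-en-3-ynoate (fragment B) | C=CC#C[C@@H](C)C(=O)OC(C)(C)C | intermediate
28 | tert-butyl (2R,3E)-3-[(R)-[(1S,2S,5R,6R)-5-(butanoyloxy)-2,6-dimethyl-2-[(1R)-4-methyl-1-[(triethylsilyl)oxy]pent-4-en-1-yl]cyclohex-3-en-1-yl](hydroxy)methyl]-2-methylhexa-3,5-dienoate | CCCC(=O)O[C@@H]1C=C[C@@]([C@H](O[Si](CC)(CC)CC)CCC(C)=C)(C)[C@H]([C@H]1C)[C@@H](O)/C(=C/C=C)[C@@H](C)C(=O)OC(C)(C)C | intermediate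
29 | tert-butyl (2R)-2-[(2R,3R)-2-[(R)-[(1S,2S,5R,6R)-5-(butanoyloxy)-2,6-dimethyl-2-[(1R)-4-methyl-1-[(triethylsilyl)oxy]pent-4-en-1-yl]cyclohex-3-en-1-yl](hydroxy)methyl]-3-ethenyloxiran-2-yl]propanoate | CCCC(=O)O[C@@H]1C=C[C@@]([C@H](O[Si](CC)(CC)CC)CCC(C)=C)(C)[C@H]([C@H]1C)[C@@H](O)[C@@]2([C@@H](C)C(=O)OC(C)(C)C)O[C@@H]2C=C | intermediate
30 | 2-O-triethylsilyl ether of 31 (not isolated) | CCCC(=O)O[C@@H]1C=C[C@@]([C@H](O[Si](CC)(CC)CC)CCC(C)=C)(C)[C@H]([C@H]1C)[C@@H](O)[C@@]2(O)[C@H](C=C)OC(=O)[C@@H]2C | intermediate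
31 | (1R,4S,5S,6R)-5-[(R)-hydroxy[(2S,3R,4R)-3-hydroxy-4-methyl-5-oxo-2-ethenyltetrahydrofuran-3-yl]methyl]-4-[(1R)-1-hydroxy-4-methylpent-4-en-1-yl]-4,6-dimethylcyclohex-2-en-1-yl butanoate | CCCC(=O)O[C@@H]1C=C[C@@]([C@H](O)CCC(C)=C)(C)[C@H]([C@H]1C)[C@@H](O)[C@@]2(O)[C@H](C=C)OC(=O)[C@@H]2C | intermediate
32 | (1R,4S,5S,6R)-5-[(R)-acetoxy[(2S,3S,4R)-3-hydroxy-4-methyl-5-oxo-2-ethenyltetrahydrofuran-3-yl]methyl]-4-[(1R)-1-acetoxy-4-methylpent-4-en-1-yl]-4,6-dimethylcyclohex-2-en-1-yl butanoate | CCCC(=O)O[C@@H]1C=C[C@@]([C@H](OC(C)=O)CCC(C)=C)(C)[C@H]([C@H]1C)[C@@H](OC(C)=O)[C@@]2(O)[C@H](C=C)OC(=O)[C@@H]2C | intermediate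
33 | CNP0211702.1: (1S,2R,5Z,7S,8S,9R,10S,11R,12R,17R)-2,9-diacetoxy-12-butanoyloxy-8-hydroxybriara-5,13-diene 7,19-lactone | CCCC(=O)O[C@@H]1C=C[C@@]2(C)[C@H]([C@H]1C)[C@@H](OC(C)=O)[C@@]1(O)[C@H](/C=C(/C)CC[C@H]2OC(C)=O)OC(=O)[C@@H]1C | target

**Step count and risks**

Total step count: 26. Longest linear sequence: 17 steps (1, 2, 4–13, 22–26). The fragment B branch (14–21) and the bromide (3) lie off it.

The three steps most likely to fail:

Step 26 (ring-closing metathesis). A trans-fused 10-membered ring with a trisubstituted alkene must form from a hindered vinyl group next to the quaternary C8 and a 1,1-disubstituted alkene, so slow initiation or oligomerisation is the main danger. The fallback sets out from triol 31 and closes the ring before acylation. In the triol the two olefin-bearing arms are no longer flanked by acetates and the free 2-, 8- and 9-hydroxyls can hydrogen-bond to gear them together. The same metathesis then gives the macrocyclic triol F1, and acetylation of its two secondary hydroxyls (Ac2O, DMAP, pyridine) comes back to the route at 33.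

Step 22 (nickel-catalysed coupling). The aldehyde is hindered, the allylic butanoate could be ionised by zerovalent nickel, and the facial selectivity at C9 rests on substrate control alone. The fallback sets out from 28 obtained as a C9 epimer mixture and replaces substrate control by reagent control. Dess–Martin oxidation gives the dienone F2, and reduction with the appropriate 2-methyl-CBS-oxazaborolidine enantiomer and catecholborane (the dienyl group acting as the large substituent) comes back to the route at 28 as the (9R) alcohol.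

Step 10 (kinetic protonation at C11). Protonation of the dienolate may occur on oxygen or with poor face selectivity and return mixtures rich in 13. The fallback sets out from 13 (or the 13/15 mixture) and uses thermodynamic instead of kinetic control. Equilibration with DBU in toluene at 60 °C should favour 15, in which the C10 substituent avoids three gauche contacts. Compound 15 is separated and 13 is recycled, so the fallback comes back to the route at 15 and makes no new compound (none F0).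

**Further compounds**
F1 | step 26 | macrocyclic triol (2,9-di-O-deacetyl 33) | CCCC(=O)O[C@@H]1C=C[C@@]2(C)[C@H]([C@H]1C)[C@@H](O)[C@@]1(O)[C@H](/C=C(/C)CC[C@H]2O)OC(=O)[C@@H]1C
F2 | step 22 | dienone (C9 ketone of 28) | CCCC(=O)O[C@@H]1C=C[C@@]([C@H](O[Si](CC)(CC)CC)CCC(C)=C)(C)[C@H]([C@H]1C)C(=O)/C(=C/C=C)[C@@H](C)C(=O)OC(C)(C)C
F0 | step 10 | none | none
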